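**Retrosynthetic overview**

1. Last disconnections: the two O‑isopropyl groups (BCl3) and the bond from chromone C3 to ring B (Negishi coupling of 6‑iodochromane 12 with 3‑iodochromone 16).
2. The dihydropyran ring (ring D) is closed on ring B at the O–C(CH3)2/CH2 bond (C2–C3 of the chromane) by a Lewis‑acid‑catalysed [1,5]‑hydride shift/cyclisation of benzylidene Meldrum's acid 6. The Meldrum's acid unit is then excised by hydrolysis and two decarboxylations.
3. Enabling feature: the pyran oxygen O1 sits on the ring B carbon next to the one that carries C4. An O‑isopropyl group on that oxygen therefore holds its methine C–H (the future C2, already bearing both methyl groups and O1) five atoms from the benzylidene carbon (the future C4). The para isopropoxy group cannot reach, and the ortho methoxy group has only primary C–H bonds.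
4. Ring order: ring B is bought (2,4,6‑trihydroxybenzaldehyde), ring D is formed in step 5, ring C (pyranone) is closed on ring A at O1–C2 in step 10, and the halves are joined in step 11.

Key step: step 5

Assumption: 1, 5 and 13 are commercial. Reagents that deliver atoms are given by name and SMILES in each step and carry no number. The target has no stereocentre; 10 and 11 are racemic at C3, and that centre is erased in step 7.

**Route**

Step 1
Reactants: 1 2,4,6‑trihydroxybenzaldehyde
Product: 2 2‑hydroxy‑4,6‑di(propan‑2‑yloxy)benzaldehyde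
Conditions: 2‑bromopropane (2.3 equiv), K2CO3, DMF, 50 °C
Reagents that add atoms: 2‑bromopropane, CC(C)Br
Why: Williamson ether synthesis; the para hydroxyl and one ortho hydroxyl should be alkylated, while the second ortho hydroxyl, hydrogen‑bonded to the formyl oxygen, is the least nucleophilic and should remain.

Step 2
Reactants: 2 2‑hydroxy‑4,6‑di(propan‑2‑yloxy)benzaldehyde
Product: 3 2‑hydroxy‑3‑iodo‑4,6‑di(propan‑2‑yloxy)benzaldehyde
Conditions: NIS (1.0 equiv), CF3CO2H (10 mol %), MeCN, 0 °C to rt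
Reagents that add atoms: N‑iodosuccinimide, O=C1CCC(=O)N1I
Why: Electrophilic aromatic iodination; the free phenol is the strongest ortho director, and the site between OH and O‑isopropyl is less crowded than the site between the two isopropoxy groups, so iodine should enter at C3.

Step 3
Reactants: 3 2‑hydroxy‑3‑iodo‑4,6‑di(propan‑2‑yloxy)benzaldehyde
Product: 4 3‑iodo‑2‑methoxy‑4,6‑di(propan‑2‑yloxy)benzaldehyde
Conditions: MeI, K2CO3, DMF, 40 °C
Reagents that add atoms: iodomethane, CI
Why: Williamson O‑methylation of the only remaining nucleophilic site, the phenoxide, in a dipolar aprotic solvent.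

Step 4
Reactants: 4 3‑iodo‑2‑methoxy‑4,6‑di(propan‑2‑yloxy)benzaldehyde; 5 2,2‑dimethyl‑1,3‑dioxane‑4,6‑dione (Meldrum's acid)
Product: 6 5‑{[3‑iodo‑2‑methoxy‑4,6‑di(propan‑2‑yloxy)phenyl]methylidene}‑2,2‑dimethyl‑1,3‑dioxane‑4,6‑dione
Conditions: piperidine (10 mol %), AcOH (10 mol %), toluene, 4 Å MS, 50 °C
Reagents that add atoms: none
Why: Knoevenagel condensation; the very acidic Meldrum's acid condenses even with hindered, donor‑rich benzaldehydes, and the symmetric acceptor leaves no alkene geometry to control.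

Step 5
Reactants: 6 5‑{[3‑iodo‑2‑methoxy‑4,6‑di(propan‑2‑yloxy)phenyl]methylidene}‑2,2‑dimethyl‑1,3‑dioxane‑4,6‑dione
Product: 8 6‑iodo‑5‑methoxy‑2,2,2',2'‑tetramethyl‑7‑(propan‑2‑yloxy)spiro[chromane‑3,5'‑[1,3]dioxane]‑4',6'‑dione, via oxocarbenium enolate zwitterion 7 (not isolated)
Conditions: Sc(OTf)3 (10 mol %), ClCH2CH2Cl (0.05 M), 80 °C
Reagents that add atoms: none
Why: Sc(OTf)3 binds the dioxanedione carbonyls and raises the electrophilicity of the benzylidene carbon, to which the methine hydrogen of the ortho isopropoxy group is transferred as hydride through a six‑membered transition state ([1,5]‑hydride shift), giving zwitterion 7 (a 2‑aryloxypropan‑2‑ylium ion and a scandium enolate). The enolate carbon then adds to the oxocarbenium carbon and so forms the O–C(CH3)2–C bond and the dihydropyran ring in a 6‑endo‑trig closure (enolate in the enolexo mode); the step is redox‑neutral, oxidising the ether carbon and reducing the benzylic carbon to the CH2 group of C4. The closest known reaction type is the Lewis‑acid‑catalysed hydride shift/cyclisation (internal redox, tert‑amino‑effect type) of ortho‑alkoxybenzylidene malonates, barbiturates and Meldrum's acids to 3,3‑disubstituted chromanes. No stereocentre is formed, because the spiro carbon carries two identical acyl arms. The step needs site selectivity among three ether groups: only the isopropoxy group ortho to the alkylidene can reach the acceptor carbon, the para isopropoxy group is held away by the ring, and the ortho methoxy group would have to give an unstabilised primary oxocarbenium ion. The two ortho substituents twist the alkylidene out of the arene plane, which should keep it electrophilic despite the donor ring and place the methine C–H over the acceptor carbon.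

Step 6
Reactants: 8 6‑iodo‑5‑methoxy‑2,2,2',2'‑tetramethyl‑7‑(propan‑2‑yloxy)spiro[chromane‑3,5'‑[1,3]dioxane]‑4',6'‑dione
Product: 10 rac‑6‑iodo‑5‑methoxy‑2,2‑dimethyl‑7‑(propan‑2‑yloxy)chromane‑3‑carboxylic acid, via malonic acid 9 (not isolated)
Conditions: LiOH·H2O, THF–H2O, rt; 1 M HCl to pH 2; then xylene, 130 °C
Reagents that add atoms: lithium hydroxide, [Li+].[OH-]
Why: Saponification of the spiro dioxanedione releases acetone and gives malonic acid 9, which should lose CO2 on heating through the cyclic six‑membered transition state (malonic acid decarboxylation) under neutral conditions, so that no C3 carbanion able to expel the aryloxide is formed; the C3 stereocentre arises as a racemate and is erased in step 7.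

Step 7
Reactants: 10 rac‑6‑iodo‑5‑methoxy‑2,2‑dimethyl‑7‑(propan‑2‑yloxy)chromane‑3‑carboxylic acid
Product: 12 6‑iodo‑5‑methoxy‑2,2‑dimethyl‑7‑(propan‑2‑yloxy)chromane, via Barton ester 11 (not isolated)
Conditions: 1‑hydroxypyridine‑2(1H)‑thione, DCC, DMAP (cat.), CH2Cl2, 0 °C to rt, dark; then t‑BuSH (10 equiv), THF, tungsten lamp, rt
Reagents that add atoms: none
Why: Barton reductive decarboxylation; the thiohydroxamate ester fragments in a radical chain to CO2 and the secondary C3 radical, which should take a hydrogen atom from the excess thiol faster than it can open by β‑scission of the C2–O bond, and alkyl radicals leave the aryl iodide untouched.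

Step 8
Reactants: 13 1‑(2,4‑dihydroxyphenyl)ethan‑1‑one
Product: 14 1‑[2‑hydroxy‑4‑(propan‑2‑yloxy)phenyl]ethan‑1‑one
Conditions: 2‑bromopropane (1.2 equiv), K2CO3, acetone, reflux
Reagents that add atoms: 2‑bromopropane, CC(C)Br
Why: Williamson ether synthesis, selective for the 4‑hydroxyl because the 2‑hydroxyl is hydrogen‑bonded to the acetyl group.

Step 9
Reactants: 14 1‑[2‑hydroxy‑4‑(propan‑2‑yloxy)phenyl]ethan‑1‑one
Product: 15 (E)‑3‑(dimethylamino)‑1‑[2‑hydroxy‑4‑(propan‑2‑yloxy)phenyl]prop‑2‑en‑1‑one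
Conditions: Me2NCH(OMe)2, toluene, 90 °C
Reagents that add atoms: N,N‑dimethylformamide dimethyl acetal, COC(OC)N(C)C
Why: Condensation of the methyl ketone with the amide acetal gives the conjugated enaminone, which should form as the more stable E isomer.

Step 10
Reactants: 15 (E)‑3‑(dimethylamino)‑1‑[2‑hydroxy‑4‑(propan‑2‑yloxy)phenyl]prop‑2‑en‑1‑one
Product: 16 3‑iodo‑7‑(propan‑2‑yloxy)‑4H‑chromen‑4‑one
Conditions: I2 (1.5 equiv), CHCl3, rt
Reagents that add atoms: iodine, II
Why: Iodocyclisation of a 2‑hydroxyaryl enaminone; iodination of the α‑carbon gives an α‑iodo iminium ion, the phenol adds to it (closure of ring C at O1–C2), and loss of dimethylamine gives the 3‑iodochromone.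

Step 11
Reactants: 12 6‑iodo‑5‑methoxy‑2,2‑dimethyl‑7‑(propan‑2‑yloxy)chromane; 16 3‑iodo‑7‑(propan‑2‑yloxy)‑4H‑chromen‑4‑one
Product: 19 3‑[5‑methoxy‑2,2‑dimethyl‑7‑(propan‑2‑yloxy)chroman‑6‑yl]‑7‑(propan‑2‑yloxy)‑4H‑chromen‑4‑one, via aryllithium 17 (not isolated), via arylzinc chloride 18 (not isolated)
Conditions: n‑BuLi (1.05 equiv), THF, −78 °C; ZnCl2 (1.1 equiv), −78 °C to rt; then 16, Pd2(dba)3 (2 mol %), RuPhos (8 mol %), THF, 60 °C
Reagents that add atoms: none
Why: Negishi coupling; iodine–lithium exchange is fast at −78 °C, transmetalation to zinc gives a nucleophile that should not add to the chromone, and a zerovalent palladium catalyst with a bulky dialkylbiarylphosphine inserts into the C3–I bond of the vinylogous ester and couples di‑ortho‑substituted arylzinc reagents.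

Step 12
Reactants: 19 3‑[5‑methoxy‑2,2‑dimethyl‑7‑(propan‑2‑yloxy)chroman‑6‑yl]‑7‑(propan‑2‑yloxy)‑4H‑chromen‑4‑one
Product: 21 glycyrrhizaisoflavone C, 7‑hydroxy‑3‑(7‑hydroxy‑5‑methoxy‑2,2‑dimethylchroman‑6‑yl)‑4H‑chromen‑4‑one, via bis(dichloroborinate) 20 (not isolated)
Conditions: BCl3 (6 equiv), CH2Cl2, −78 to 0 °C; then H2O–MeOH
Reagents that add atoms: none
Why: Lewis‑acid dealkylation; BCl3 cleaves aryl isopropyl ethers by loss of the secondary alkyl group as 2‑chloropropane at temperatures at which an aryl methyl ether without a chelating carbonyl neighbour should survive, and the tertiary ring ether of the chromane, if it ionises at all, stays tethered and should reclose.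

**Compound list**

1 | 2,4,6‑trihydroxybenzaldehyde | O=Cc1c(O)cc(O)cc1O | starting material
2 | 2‑hydroxy‑4,6‑di(propan‑2‑yloxy)benzaldehyde | O=Cc1c(O)cc(OC(C)C)cc1OC(C)C | intermediate
3 | 2‑hydroxy‑3‑iodo‑4,6‑di(propan‑2‑yloxy)benzaldehyde | O=Cc1c(O)c(I)c(OC(C)C)cc1OC(C)C | intermediate
4 | 3‑iodo‑2‑methoxy‑4,6‑di(propan‑2‑yloxy)benzaldehyde | COc1c(I)c(OC(C)C)cc(OC(C)C)c1C=O | intermediate
5 | 2,2‑dimethyl‑1,3‑dioxane‑4,6‑dione (Meldrum's acid) | CC1(C)OC(=O)CC(=O)O1 | starting material
6 | 5‑{[3‑iodo‑2‑methoxy‑4,6‑di(propan‑2‑yloxy)phenyl]methylidene}‑2,2‑dimethyl‑1,3‑dioxane‑4,6‑dione | COc1c(I)c(OC(C)C)cc(OC(C)C)c1C=C1C(=O)OC(C)(C)OC1=O | intermediate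
7 | zwitterion after hydride shift (2‑aryloxypropan‑2‑ylium ion / dioxanedione enolate) | COc1c(I)c(OC(C)C)cc([O+]=C(C)C)c1CC1=C([O-])OC(C)(C)OC1=O | intermediate (not isolated)
8 | 6‑iodo‑5‑methoxy‑2,2,2',2'‑tetramethyl‑7‑(propan‑2‑yloxy)spiro[chromane‑3,5'‑[1,3]dioxane]‑4',6'‑dione | COc1c(I)c(OC(C)C)cc2OC(C)(C)C3(Cc12)C(=O)OC(C)(C)OC3=O | intermediate
9 | 6‑iodo‑5‑methoxy‑2,2‑dimethyl‑7‑(propan‑2‑yloxy)chromane‑3,3‑dicarboxylic acid | COc1c(I)c(OC(C)C)cc2OC(C)(C)C(Cc12)(C(O)=O)C(O)=O | intermediate (not isolated)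
10 | rac‑6‑iodo‑5‑methoxy‑2,2‑dimethyl‑7‑(propan‑2‑yloxy)chromane‑3‑carboxylic acid | COc1c(I)c(OC(C)C)cc2OC(C)(C)C(Cc12)C(O)=O | intermediate
11 | rac‑2‑thioxopyridin‑1(2H)‑yl 6‑iodo‑5‑methoxy‑2,2‑dimethyl‑7‑(propan‑2‑yloxy)chromane‑3‑carboxylate (Barton ester) | COc1c(I)c(OC(C)C)cc2OC(C)(C)C(Cc12)C(=O)On1ccccc1=S | intermediate (not isolated)
12 | 6‑iodo‑5‑methoxy‑2,2‑dimethyl‑7‑(propan‑2‑yloxy)chromane | COc1c(I)c(OC(C)C)cc2OC(C)(C)CCc12 | intermediate
13 | 1‑(2,4‑dihydroxyphenyl)ethan‑1‑one | CC(=O)c1ccc(O)cc1O | starting material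
14 | 1‑[2‑hydroxy‑4‑(propan‑2‑yloxy)phenyl]ethan‑1‑one | CC(=O)c1ccc(OC(C)C)cc1O | intermediate
15 | (E)‑3‑(dimethylamino)‑1‑[2‑hydroxy‑4‑(propan‑2‑yloxy)phenyl]prop‑2‑en‑1‑one | CN(C)/C=C/C(=O)c1ccc(OC(C)C)cc1O | intermediate
16 | 3‑iodo‑7‑(propan‑2‑yloxy)‑4H‑chromen‑4‑one | CC(C)Oc1ccc2c(c1)occ(I)c2=O | intermediate
17 | [5‑methoxy‑2,2‑dimethyl‑7‑(propan‑2‑yloxy)chroman‑6‑yl]lithium | COc1c([Li])c(OC(C)C)cc2OC(C)(C)CCc12 | intermediate (not isolated)
18 | chloro[5‑methoxy‑2,2‑dimethyl‑7‑(propan‑2‑yloxy)chroman‑6‑yl]zinc | COc1c([Zn]Cl)c(OC(C)C)cc2OC(C)(C)CCc12 | intermediate (not isolated)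
19 | 3‑[5‑methoxy‑2,2‑dimethyl‑7‑(propan‑2‑yloxy)chroman‑6‑yl]‑7‑(propan‑2‑yloxy)‑4H‑chromen‑4‑one | COc1c(-c3coc4cc(OC(C)C)ccc4c3=O)c(OC(C)C)cc2OC(C)(C)CCc12 | intermediate
20 | bis(dichloroborinate) of the target (both phenol oxygens as O–BCl2) | COc1c(-c3coc4cc(OB(Cl)Cl)ccc4c3=O)c(OB(Cl)Cl)cc2OC(C)(C)CCc12 | intermediate (not isolated)
21 | glycyrrhizaisoflavone C, 7‑hydroxy‑3‑(7‑hydroxy‑5‑methoxy‑2,2‑dimethylchroman‑6‑yl)‑4H‑chromen‑4‑one | COc1c(-c3coc4cc(O)ccc4c3=O)c(O)cc2OC(C)(C)CCc12 | target

**Step count**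

Total: 12 steps. Longest linear sequence: 9 steps (steps 1–7, 11, 12); steps 8–10 make the chromone partner.

**Steps most likely to fail**

Step 5. What may go wrong: hydride transfer that is too slow on a benzylidene carbon deactivated by three alkoxy donors; collapse of zwitterion 7 by proton transfer from a methyl group of the oxocarbenium ion to the enolate instead of bond formation between two fully substituted carbons; or dealkylative lactonisation of the ortho ether oxygen onto a dioxanedione carbonyl. The fallback sets out from 4 and comes back at 12, and closes the ring at oxygen instead. BCl3 (1.1 equiv, CH2Cl2, −78 °C) should remove only the isopropyl group ortho to the formyl group, through the six‑membered boron chelate, and give 6‑hydroxy‑3‑iodo‑2‑methoxy‑4‑(propan‑2‑yloxy)benzaldehyde F1. A catalytic Petasis‑type condensation of this salicylaldehyde with (2‑methylprop‑1‑en‑1‑yl)boronic acid (dibenzylamine 20 mol %, 1,4‑dioxane, 90 °C), followed in the same flask by loss of the amine and oxa‑6π electrocyclisation, should give 6‑iodo‑5‑methoxy‑2,2‑dimethyl‑7‑(propan‑2‑yloxy)‑2H‑chromene F2. Diimide reduction of the C3=C4 double bond (2‑nitrobenzenesulfonohydrazide, Et3N, MeCN, rt), which leaves the aryl iodide alone, should then give 12.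

Step 7. What may go wrong: ring opening of the C3 radical by β‑scission of the C2–O bond (loss of an aryloxyl radical) faster than hydrogen‑atom transfer, or incomplete acylation of the hindered acid. The fallback sets out from 10 and comes back at 12, without a radical at C3. BH3·SMe2 (THF, 0 °C to rt) should reduce the acid to rac‑[6‑iodo‑5‑methoxy‑2,2‑dimethyl‑7‑(propan‑2‑yloxy)chroman‑3‑yl]methanol F3. Dess–Martin periodinane (CH2Cl2, rt) should give rac‑6‑iodo‑5‑methoxy‑2,2‑dimethyl‑7‑(propan‑2‑yloxy)chromane‑3‑carbaldehyde F4. Tsuji–Wilkinson decarbonylation with RhCl(PPh3)3 (1 equiv, toluene, 110 °C) should then give 12 by extrusion of CO and C–H reductive elimination at rhodium; the di‑ortho‑substituted, donor‑rich aryl iodide is a poor partner for oxidative addition.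

Step 11. What may go wrong: slow transmetalation and reductive elimination at the di‑ortho‑alkoxy arylzinc, so that protodemetalation and homocoupling take over, or addition of the organometallic to C2 of the chromone. The fallback sets out from 12 and comes back at 19, with an isolable boron nucleophile. Iodine–lithium exchange (n‑BuLi, THF, −78 °C) and quench with 2‑isopropoxy‑4,4,5,5‑tetramethyl‑1,3,2‑dioxaborolane should give 2‑[5‑methoxy‑2,2‑dimethyl‑7‑(propan‑2‑yloxy)chroman‑6‑yl]‑4,4,5,5‑tetramethyl‑1,3,2‑dioxaborolane F5. This boronate is purified and coupled with 16 in a Suzuki–Miyaura reaction (Pd(OAc)2, SPhos, K3PO4, toluene–H2O, 80 °C) to give 19.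

**Further compounds**

F1 | step 5 | 6‑hydroxy‑3‑iodo‑2‑methoxy‑4‑(propan‑2‑yloxy)benzaldehyde | COc1c(I)c(OC(C)C)cc(O)c1C=O
F2 | step 5 | 6‑iodo‑5‑methoxy‑2,2‑dimethyl‑7‑(propan‑2‑yloxy)‑2H‑chromene | COc1c(I)c(OC(C)C)cc2OC(C)(C)C=Cc12
F3 | step 7 | rac‑[6‑iodo‑5‑methoxy‑2,2‑dimethyl‑7‑(propan‑2‑yloxy)chroman‑3‑yl]methanol | COc1c(I)c(OC(C)C)cc2OC(C)(C)C(CO)Cc12
F4 | step 7 | rac‑6‑iodo‑5‑methoxy‑2,2‑dimethyl‑7‑(propan‑2‑yloxy)chromane‑3‑carbaldehyde | COc1c(I)c(OC(C)C)cc2OC(C)(C)C(C=O)Cc12
F5 | step 11 | 2‑[5‑methoxy‑2,2‑dimethyl‑7‑(propan‑2‑yloxy)chroman‑6‑yl]‑4,4,5,5‑tetramethyl‑1,3,2‑dioxaborolane | COc1c(B3OC(C)(C)C(C)(C)O3)c(OC(C)C)cc2OC(C)(C)CCc12
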